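**Retrosynthetic overview**
1. The strategy rests on the cyclohept-2-ene-1,4-diol unit of the seven-membered ring: the ester oxygen on C6 and the hydroxyl on C9 sit on the two allylic carbons of the C7=C8(CH3) alkene, so both C–O bonds are traced back to one O2 added across C6 and C9 of a C6=C7–C8=C9 diene.
2. Target ⇐ C9 ketone (hydride from the α face, after vanilloylation of the 6α-hydroxyl) ⇐ 6α,9α-endoperoxide (amine-induced peroxide fragmentation with loss of H9) ⇐ trans-fused dauca-6,8-diene with the C4 oxygen silylated.
3. Diene ⇐ dienyl triflate ⇐ C6-keto-C7=C8 enone ⇐ ring-closing metathesis of a cyclopentane carrying a vinyl carbinol chain on C5 and a 3-methylbut-3-enyl chain on C1.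
4. Ring order: the five-membered ring is bought (3-ethoxycyclopentenone) and decorated (C1 by asymmetric methyl conjugate addition, C5 by aldol with acrolein, C4 by isopropyl Grignard addition); the seven-membered ring is closed second; the 1,2-dioxine ring is closed third in the key step and opened again.

Key step: step 10

Numbering used throughout: five-membered ring C1(CH3)–C2–C3–C4–C5, seven-membered ring C5–C6–C7–C8(CH3)–C9–C10–C1; β is the face of the C1 methyl; compounds 14 to 27 are trans-fused (C1 methyl β, H5 α).
Assumption: the ligand antipode named in step 2 is taken to give the (S) quaternary carbon; if the sense of induction is the reverse, the mirror-image ligand is used.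

**Step 1**
Reactants: 1 4-bromo-2-methylbut-1-ene; 2 3-ethoxycyclopent-2-en-1-one
Product: 5 3-(3-methylbut-3-en-1-yl)cyclopent-2-en-1-one, via Grignard reagent 3 (not isolated), via magnesium alkoxide adduct 4 (not isolated)
Conditions: Mg, THF, rt; then 2, THF, 0 °C; then 1 M HCl, 0 °C
Reagents that add atoms: water, O
Why: Stork–Danheiser transposition: the Grignard reagent adds 1,2 to the vinylogous ester and cold dilute acid converts the enol-ether carbinol into the 3-alkylcyclopentenone with loss of ethanol and water, conditions too mild to isomerise the 1,1-disubstituted alkene.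

**Step 2**
Reactants: 5 3-(3-methylbut-3-en-1-yl)cyclopent-2-en-1-one; 6 trimethylaluminium
Product: 8 (S)-trimethyl{[3-methyl-3-(3-methylbut-3-en-1-yl)cyclopent-1-en-1-yl]oxy}silane, via dimethylaluminium enolate 7 (not isolated)
Conditions: Me3Al, copper thiophene-2-carboxylate (C5H3CuO2S, 5 mol %), (S,S)-N,N-bis(1-phenylethyl)-P,P-diphenylphosphinous amide (10 mol %), Et2O, −30 °C; then TMSOTf, −30 → 0 °C
Reagents that add atoms: trimethylaluminium (6), C[Al](C)C; trimethylsilyl trifluoromethanesulfonate, C[Si](C)(C)OS(=O)(=O)C(F)(F)F
Why: Copper-catalysed asymmetric conjugate addition of a trialkylaluminium to a 3-alkylcyclopentenone creates the quaternary carbon (later C1) under ligand control, and O-silylation of the aluminium enolate fixes the enolate on the side of the new quaternary carbon for step 3.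

**Step 3**
Reactants: 8 (S)-silyl enol ether; 9 acrolein
Product: 11 (2S,3S)-2-(1-hydroxyprop-2-en-1-yl)-3-methyl-3-(3-methylbut-3-en-1-yl)cyclopentan-1-one (both carbinol epimers), via lithium enolate 10 (not isolated)
Conditions: MeLi, THF, 0 °C → rt; then acrolein, −78 °C; sat. NH4Cl at −78 °C
Reagents that add atoms: acrolein (9), C=CC=O
Why: Methyllithium cleaves the silyl enol ether to the regiodefined lithium enolate, which should add 1,2 to acrolein (kinetic aldol) on the face anti to the longer chain on the neighbouring quaternary carbon, so the new C5 substituent comes out cis to the methyl (the arrangement that later gives the trans ring fusion); the carbinol centre is a mixture that is erased in step 6.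

**Step 4**
Reactants: 11 aldol adduct; 12 isopropylmagnesium chloride
Product: 13 (1R,2S,3S)-2-(1-hydroxyprop-2-en-1-yl)-3-methyl-3-(3-methylbut-3-en-1-yl)-1-(propan-2-yl)cyclopentan-1-ol (both carbinol epimers)
Conditions: iPrMgCl (3 equiv), anhydrous CeCl3, THF, −78 → 0 °C; sat. NH4Cl
Reagents that add atoms: isopropylmagnesium chloride (12), CC(C)[Mg]Cl
Why: CeCl3-promoted Grignard addition suppresses enolisation and β-hydride reduction, and the isopropyl group should enter C4 trans to the adjacent C5 side chain and anti to the C1 methyl, placing the tertiary hydroxyl on the β face (4R in the final numbering).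

**Step 5**
Reactants: 13 triene diol
Product: 14 (1S,4R,5S)-dauc-7-ene-4,6-diol (both C6 epimers)
Conditions: second-generation Grubbs catalyst RuCl2(=CHPh)(PCy3)(H2IMes) (5 mol %), CH2Cl2 (0.005 M), 40 °C
Reagents that add atoms: none
Why: Ring-closing metathesis between the vinyl carbinol and the 1,1-disubstituted alkene closes the seven-membered ring as the trisubstituted C7=C8 alkene with loss of ethene, and the trans-disposed chains give the trans-fused bicycle.

**Step 6**
Reactants: 14 bicyclic diol
Product: 15 (1S,4R,5R)-4-hydroxydauc-7-en-6-one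
Conditions: Dess–Martin periodinane, NaHCO3, CH2Cl2, 0 °C → rt
Reagents that add atoms: none
Why: Dess–Martin oxidation converts both C6 epimers of the secondary allylic alcohol into one enone under buffered, non-enolising conditions that leave the tertiary C4 hydroxyl and the C5 configuration untouched.

**Step 7**
Reactants: 15 hydroxy enone
Product: 16 (1S,4R,5R)-4-(triethylsilyloxy)dauc-7-en-6-one
Conditions: TESOTf, 2,6-lutidine, CH2Cl2, −78 → 0 °C
Reagents that add atoms: triethylsilyl trifluoromethanesulfonate, CC[Si](CC)(CC)OS(=O)(=O)C(F)(F)F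
Why: A silyl triflate with 2,6-lutidine silylates the hindered tertiary alcohol, which prevents its triflation and retro-aldol cleavage in step 8 and later adds bulk to the β face next to C6.

**Step 8**
Reactants: 16 silyloxy enone
Product: 17 (1R,4R,5R)-4-(triethylsilyloxy)dauca-6,8-dien-6-yl trifluoromethanesulfonate
Conditions: Tf2O, 2,6-di-tert-butyl-4-methylpyridine, CH2Cl2, 0 °C → rt
Reagents that add atoms: trifluoromethanesulfonic anhydride, O=S(=O)(OS(=O)(=O)C(F)(F)F)C(F)(F)F
Why: O-triflation of the enone and γ-deprotonation by the hindered pyridine is the standard route to through-conjugated dienyl triflates; loss of the ring proton H9 should be preferred because it gives the more substituted endocyclic C8=C9 bond, while H5 is buried between two fully substituted carbons.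

**Step 9**
Reactants: 17 dienyl triflate
Product: 18 (1R,4R,5R)-4-(triethylsilyloxy)dauca-6,8-diene
Conditions: Pd(OAc)2 (5 mol %), PPh3 (10 mol %), HCO2H, Bu3N, DMF, 60 °C
Reagents that add atoms: none
Why: Palladium-catalysed formate reduction of an alkenyl triflate (oxidative addition to zerovalent palladium, decarboxylation of the formate, reductive elimination) replaces OTf by H without moving either double bond.

**Step 10**
Reactants: 18 silyl-protected dienol
Product: 19 (1R,4R,5S,6S,9S)-6,9-epidioxy-4-(triethylsilyloxy)dauc-7-ene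
Conditions: O2, tetraphenylporphyrin (cat.), CH2Cl2, −40 °C, visible light
Reagents that add atoms: dioxygen, O=O
Why: Sensitised singlet oxygen adds suprafacially across C6 and C9 of the ring-held s-cis diene in a concerted hetero-Diels–Alder reaction, forming the C6–O and C9–O bonds and moving the alkene to C7=C8. The closest known reaction type is the photooxygenation of cyclohepta-1,3-dienes and other cyclic 1,3-dienes to bicyclic endoperoxides. The 1,2-dioxine ring (O, O, C6, C7, C8, C9) is closed by [4+2] cycloaddition, giving a 6,7-dioxabicyclo[3.2.2]non-8-ene with C10–C1–C5 as the three-atom bridge. C6 and C9 are created together: suprafacial addition makes the two C–O bonds cis, and the face is set by the axial β-methyl on C1 (1,3 to C9) and the β-silyloxy group on C4 (1,3 to C6), so oxygen should arrive on the α face, cis to H5. The step needs cycloaddition to win over the ene reaction at the trisubstituted C8=C9 bond and α attack to win over β attack; the cisoid geometry enforced by the ring and the electron-rich trialkyl diene favour cycloaddition, low temperature in a non-polar solvent disfavours the ene path, and silylation of O4 removes a hydroxyl that could steer oxygen to the β face.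

**Step 11**
Reactants: 19 endoperoxide
Product: 20 (1R,4R,5S,6S)-6-hydroxy-4-(triethylsilyloxy)dauc-7-en-9-one
Conditions: Et3N, CH2Cl2, 0 °C → rt
Reagents that add atoms: none
Why: Kornblum–DeLaMare rearrangement: the amine should remove H9, flanked only by C10H2 and the C8 methyl, rather than H6, which sits next to the congested C5 and the C4 silyloxy group, and O–O cleavage then gives the C9 ketone and leaves the 6α-hydroxyl with its configuration unchanged.

**Step 12**
Reactants: 21 vanillic acid
Product: 23 4-(tert-butyldimethylsilyloxy)-3-methoxybenzoic acid, via bis-silylated vanillic acid 22 (not isolated)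
Conditions: TBSCl (2.5 equiv), imidazole, DMF, rt; then AcOH/THF/H2O, rt
Reagents that add atoms: tert-butyldimethylsilyl chloride, CC(C)(C)[Si](C)(C)Cl
Why: Exhaustive silylation followed by selective hydrolysis of the labile silyl ester is the usual protection of a hydroxybenzoic acid and leaves the phenol as the aryl silyl ether.

**Step 13**
Reactants: 20 hydroxy enone; 23 silyl-protected vanillic acid
Product: 25 (1R,4R,5S,6S)-9-oxo-4-(triethylsilyloxy)dauc-7-en-6-yl 4-(tert-butyldimethylsilyloxy)-3-methoxybenzoate, via acid chloride 24 (not isolated)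
Conditions: 23, (COCl)2, cat. DMF, CH2Cl2, 0 °C → rt, evaporate; then 20, Et3N, DMAP, CH2Cl2, 0 °C → rt
Reagents that add atoms: none
Why: DMAP-catalysed acylation by the acid chloride esterifies the only free hydroxyl, the secondary allylic C6–OH, with retention since the C6–O bond is not touched.

**Step 14**
Reactants: 25 keto ester
Product: 26 (1R,4R,5S,6S,9R)-9-hydroxy-4-(triethylsilyloxy)dauc-7-en-6-yl 4-(tert-butyldimethylsilyloxy)-3-methoxybenzoate
Conditions: NaBH4, CeCl3·7H2O, MeOH, −78 °C
Reagents that add atoms: none
Why: Luche reduction gives clean 1,2-reduction of the enone, and hydride should attack C9 from the α face, anti to the axial C1 methyl that is 1,3 to the carbonyl, giving the 9β-alcohol while the ester and both silyl ethers survive at −78 °C.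

**Step 15**
Reactants: 26 bis-silyl ether
Product: 27 (1R,4R,5S,6S,9R)-4,9-dihydroxydauc-7-en-6-yl 4-hydroxy-3-methoxybenzoate (target)
Conditions: TBAF, AcOH, THF, 0 °C → rt
Reagents that add atoms: none
Why: Fluoride cleaves the aryl silyl ether and the tertiary triethylsilyl ether in one operation, and the acetic acid buffer keeps the allylic ester from base-induced hydrolysis or acyl transfer.

**Compound list**
1 | 4-bromo-2-methylbut-1-ene | CC(=C)CCBr | starting material
2 | 3-ethoxycyclopent-2-en-1-one | CCOC1=CC(=O)CC1 | starting material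
3 | (3-methylbut-3-en-1-yl)magnesium bromide (formed in the flask) | C=C(C)CC[Mg]Br | intermediate
4 | bromomagnesium 3-ethoxy-1-(3-methylbut-3-en-1-yl)cyclopent-2-en-1-olate (formed in the flask) | CCOC1=CC(CCC(C)=C)(O[Mg]Br)CC1 | intermediate
5 | 3-(3-methylbut-3-en-1-yl)cyclopent-2-en-1-one | O=C1C=C(CCC(C)=C)CC1 | intermediate
6 | trimethylaluminium | C[Al](C)C | starting material
7 | dimethylaluminium (S)-3-methyl-3-(3-methylbut-3-en-1-yl)cyclopent-1-en-1-olate (formed in the flask) | C[C@]1(CCC(C)=C)CCC(O[Al](C)C)=C1 | intermediate
8 | (S)-trimethyl{[3-methyl-3-(3-methylbut-3-en-1-yl)cyclopent-1-en-1-yl]oxy}silane | C[C@]1(CCC(C)=C)CCC(O[Si](C)(C)C)=C1 | intermediate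
9 | acrolein (prop-2-enal) | C=CC=O | starting material
10 | lithium (S)-3-methyl-3-(3-methylbut-3-en-1-yl)cyclopent-1-en-1-olate (formed in the flask) | C[C@]1(CCC(C)=C)CCC(O[Li])=C1 | intermediate
11 | (2S,3S)-2-(1-hydroxyprop-2-en-1-yl)-3-methyl-3-(3-methylbut-3-en-1-yl)cyclopentan-1-one, both carbinol epimers | C=CC(O)[C@@H]1[C@@](C)(CCC(C)=C)CCC1=O | intermediate
12 | isopropylmagnesium chloride | CC(C)[Mg]Cl | starting material
13 | (1R,2S,3S)-2-(1-hydroxyprop-2-en-1-yl)-3-methyl-3-(3-methylbut-3-en-1-yl)-1-(propan-2-yl)cyclopentan-1-ol, both carbinol epimers | C=CC(O)[C@@H]1[C@@](C)(CCC(C)=C)CC[C@@]1(O)C(C)C | intermediate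
14 | (1S,4R,5S)-dauc-7-ene-4,6-diol, both C6 epimers | OC1C=C(C)CC[C@@]2(C)CC[C@@](O)(C(C)C)[C@H]12 | intermediate
15 | (1S,4R,5R)-4-hydroxydauc-7-en-6-one | O=C1C=C(C)CC[C@@]2(C)CC[C@@](O)(C(C)C)[C@H]12 | intermediate
16 | (1S,4R,5R)-4-(triethylsilyloxy)dauc-7-en-6-one | O=C1C=C(C)CC[C@@]2(C)CC[C@@](O[Si](CC)(CC)CC)(C(C)C)[C@H]12 | intermediate
17 | (1R,4R,5R)-4-(triethylsilyloxy)dauca-6,8-dien-6-yl trifluoromethanesulfonate | O=S(=O)(OC1=CC(C)=CC[C@@]2(C)CC[C@@](O[Si](CC)(CC)CC)(C(C)C)[C@H]12)C(F)(F)F | intermediate
18 | (1R,4R,5R)-4-(triethylsilyloxy)dauca-6,8-diene | C1=CC(C)=CC[C@@]2(C)CC[C@@](O[Si](CC)(CC)CC)(C(C)C)[C@H]12 | intermediate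
19 | (1R,4R,5S,6S,9S)-6,9-epidioxy-4-(triethylsilyloxy)dauc-7-ene | O1[C@H]2C=C(C)[C@@H](O1)C[C@@]3(C)CC[C@@](O[Si](CC)(CC)CC)(C(C)C)[C@H]23 | intermediate
20 | (1R,4R,5S,6S)-6-hydroxy-4-(triethylsilyloxy)dauc-7-en-9-one | O[C@H]1C=C(C)C(=O)C[C@@]2(C)CC[C@@](O[Si](CC)(CC)CC)(C(C)C)[C@H]12 | intermediate
21 | vanillic acid (4-hydroxy-3-methoxybenzoic acid) | COc1cc(C(=O)O)ccc1O | starting material
22 | tert-butyldimethylsilyl 4-(tert-butyldimethylsilyloxy)-3-methoxybenzoate (formed in the flask) | COc1cc(C(=O)O[Si](C)(C)C(C)(C)C)ccc1O[Si](C)(C)C(C)(C)C | intermediate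
23 | 4-(tert-butyldimethylsilyloxy)-3-methoxybenzoic acid | COc1cc(C(=O)O)ccc1O[Si](C)(C)C(C)(C)C | intermediate
24 | 4-(tert-butyldimethylsilyloxy)-3-methoxybenzoyl chloride (formed in the flask) | COc1cc(C(=O)Cl)ccc1O[Si](C)(C)C(C)(C)C | intermediate
25 | (1R,4R,5S,6S)-9-oxo-4-(triethylsilyloxy)dauc-7-en-6-yl 4-(tert-butyldimethylsilyloxy)-3-methoxybenzoate | COc1cc(C(=O)O[C@H]2C=C(C)C(=O)C[C@@]3(C)CC[C@@](O[Si](CC)(CC)CC)(C(C)C)[C@H]23)ccc1O[Si](C)(C)C(C)(C)C | intermediate
26 | (1R,4R,5S,6S,9R)-9-hydroxy-4-(triethylsilyloxy)dauc-7-en-6-yl 4-(tert-butyldimethylsilyloxy)-3-methoxybenzoate | COc1cc(C(=O)O[C@H]2C=C(C)[C@H](O)C[C@@]3(C)CC[C@@](O[Si](CC)(CC)CC)(C(C)C)[C@H]23)ccc1O[Si](C)(C)C(C)(C)C | intermediate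
27 | (1R,4R,5S,6S,9R)-4,9-dihydroxydauc-7-en-6-yl 4-hydroxy-3-methoxybenzoate | COc1cc(C(=O)O[C@H]2C=C(C)[C@H](O)C[C@@]3(C)CC[C@@](O)(C(C)C)[C@H]23)ccc1O | target

**Step count**
Total: 15 steps. Longest linear sequence: 14 steps (steps 1 to 11 and 13 to 15); step 12 is a one-step side branch.

**Steps most likely to fail**

Step 10. Hydrogen abstraction by singlet oxygen at the C8 methyl or at C10 (ene reaction at the trisubstituted alkene) may outrun the cycloaddition, and oxygen may also approach from the β face. Fallback: setting out from diene 18, the same endoperoxide would be made without singlet oxygen by cation-radical chain oxygenation, using ground-state O2 and catalytic tris(4-bromophenyl)aminium hexachloroantimonate, (4-BrC6H4)3N SbCl6, in CH2Cl2 at −78 °C. The diene radical cation takes up triplet oxygen and closes the same 1,2-dioxine, a pathway with no ene branch. It returns to the route at 19 and makes no new compound (F0).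

Step 11. The base may abstract H6 instead of H9, giving the regioisomeric C6 ketone, or the hydroxy enone may isomerise further to the 1,4-diketone on prolonged exposure to base. Fallback: setting out from endoperoxide 19, the O–O bond is reduced with thiourea in MeOH to the cis-6α,9α-diol F1. The less hindered C9 carbinol is then oxidised selectively with catalytic TEMPO and PhI(OAc)2 in CH2Cl2, an oxoammonium oxidation that is strongly retarded at the C6 carbinol next to the congested C5. This returns to the route at hydroxy enone 20.

Step 8. Proton loss from the C8 methyl (exocyclic methylene isomer) or from C5 (cross-conjugated isomer) may compete with loss of H9, and ionisation next to the silyloxy group may erode material. Fallback: setting out from enone 16, the regiochemistry is set under equilibrating silyl transfer instead: TMSOTf and Et3N in CH2Cl2 (0 °C → rt) give the endocyclic trimethylsilyl dienol ether F2. MeLi in THF cleaves it to the lithium dienolate F3, which is O-triflated at −78 °C with N-(5-chloropyridin-2-yl)-1,1,1-trifluoro-N-(trifluoromethylsulfonyl)methanesulfonamide. This returns to the route at dienyl triflate 17.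

**Further compounds**
F0 | step 10 | none | none
F1 | step 11 | (1R,4R,5S,6S,9S)-4-(triethylsilyloxy)dauc-7-ene-6,9-diol | O[C@H]1C=C(C)[C@@H](O)C[C@@]2(C)CC[C@@](O[Si](CC)(CC)CC)(C(C)C)[C@H]12
F2 | step 8 | 4-(triethylsilyloxy)-6-(trimethylsilyloxy)dauca-6,8-diene, configuration at C1, C4 and C5 as in 16 | C[Si](C)(C)OC1=CC(C)=CC[C@@]2(C)CC[C@@](O[Si](CC)(CC)CC)(C(C)C)[C@H]12
F3 | step 8 | lithium 4-(triethylsilyloxy)dauca-6,8-dien-6-olate, configuration at C1, C4 and C5 as in 16 | [Li]OC1=CC(C)=CC[C@@]2(C)CC[C@@](O[Si](CC)(CC)CC)(C(C)C)[C@H]12
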